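**Assumptions:** the target is drawn as one of two rapidly interconverting enol tautomers (C2/C4); commercial (1R,5R)-(+)-α-pinene of ≥97% ee is used. Target numbering used below: C1 = prenylated bridgehead next to C8 (CMe2), C2–C3–C4 = enolised diketone bridge, C5 = benzoylated bridgehead, C6 = CH2, C7 = CH(prenyl), C9 = bridging ketone.

## Retrosynthetic overview

1. Target ⇒ C3–prenyl bond by zerovalent-palladium O→C prenyl transposition of a 2-prenyloxy vinylogous ester; C5–benzoyl bond by bridgehead lithiation/benzoylation of the bicyclic trione core.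
2. Bicyclic trione ⇒ Effenberger annulation of malonyl dichloride (C5–C4 and C1–C2; trione ring formed second) onto a regiodefined cyclohexenyl silyl ether.
3. Cyclohexenyl silyl ether ⇒ visible-light radical-cation 1,3-shift of a 1-silyloxyvinyl cyclobutane (C1–C8 bond; six-membered carbocycle formed first, by ring expansion).
4. Cyclobutane ⇒ (+)-α-pinene by ozonolysis, aldehyde-selective Wittig, α-prenylation and enol silylation; the pinene C5 stereocentre becomes C7 and later directs C1 and C5.

## Route

Step 1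
Reactants: 1 (1R,5R)-(+)-α-pinene; 2 ozone
Product: 4 2-[(1S,3S)-3-acetyl-2,2-dimethylcyclobutyl]acetaldehyde (cis-pinonaldehyde), via secondary ozonide 3 (not isolated)
Conditions: O3, CH2Cl2, −78 °C; then PPh3, −78 °C to rt
Reagents that add atoms: ozone, O=[O+][O-]
Why: Criegee ozonolysis cleaves the only C=C bond and the phosphine work-up stops at the keto aldehyde; the ring CH that becomes C7 is not touched and keeps the pinene configuration.

Step 2
Reactants: 4 cis-pinonaldehyde; 5 isopropyltriphenylphosphonium iodide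
Product: 6 1-[(1S,3R)-2,2-dimethyl-3-(3-methylbut-2-en-1-yl)cyclobutyl]ethan-1-one
Conditions: 5, n-BuLi, THF, 0 °C; then 4, −78 °C to 0 °C
Reagents that add atoms: isopropyltriphenylphosphonium iodide, CC(C)[P+](c1ccccc1)(c1ccccc1)c1ccccc1.[I-]
Why: Wittig olefination, in which the hindered non-stabilised isopropylidene ylide reacts with the aldehyde much faster than with the methyl ketone; no stereocentre is formed.

Step 3
Reactants: 6 cyclobutyl methyl ketone; 7 prenyl bromide (1-bromo-3-methylbut-2-ene)
Product: 9 1-[(1S,3R)-2,2-dimethyl-3-(3-methylbut-2-en-1-yl)cyclobutyl]-5-methylhex-4-en-1-one, via lithium enolate 8 (not isolated)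
Conditions: LiN(i-Pr)2 (LDA), THF, −78 °C; then 7, −78 to −20 °C
Reagents that add atoms: prenyl bromide, CC(C)=CCBr
Why: Kinetic enolate alkylation: the amide base removes a methyl proton rather than the hindered cyclobutyl methine and the terminal enolate displaces the allylic bromide by SN2; no stereocentre is formed.

Step 4
Reactants: 9 cyclobutyl homoprenyl ketone; 10 tert-butyldimethylsilyl chloride
Product: 12 tert-butyl({1-[(1S,3R)-2,2-dimethyl-3-(3-methylbut-2-en-1-yl)cyclobutyl]-5-methylhexa-1,4-dien-1-yl}oxy)dimethylsilane (Z/E mixture), via lithium enolate 11 (not isolated)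
Conditions: LiN(i-Pr)2 (LDA), THF, −78 °C; then TBSCl, DMPU, −78 °C to rt
Reagents that add atoms: tert-butyldimethylsilyl chloride, CC(C)(C)[Si](C)(C)Cl
Why: Kinetic enolisation toward the side-chain CH2 (not the ring methine) followed by O-silylation of the enolate places the enol double bond toward C1; its geometry is inconsequential.

Step 5
Reactants: 12 silyloxyvinyl cyclobutane
Product: 14 tert-butyl{[(4R)-5,5-dimethyl-4,6-bis(3-methylbut-2-en-1-yl)cyclohex-1-en-1-yl]oxy}dimethylsilane (both C6 epimers), via distonic radical cation 13 (not isolated)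
Conditions: Ru(bpz)3(PF6)2 (2 mol %), 450 nm LEDs, degassed MeNO2, rt
Reagents that add atoms: none
Why: Proposed new method: the excited divalent ruthenium photocatalyst (about +1.4 V vs SCE) oxidises only the silyl enol ether (about +1.3 to +1.5 V; the prenyl alkenes lie near +1.9 V), the radical cation relieves cyclobutane strain by cleaving the bond between the allylic ring carbon and the CMe2 carbon to give distonic 13 (2-silyloxyallyl radical plus tertiary cation), the cation is recaptured at the far allyl terminus through a six-membered transition state to form the C1–C8 bond, and back electron transfer from the reduced catalyst (or from 12 in a chain) releases 14 with the double bond regiospecifically toward C5; the stereocentre that becomes C7 is not a reacting atom and is retained, and the new C1 centre is erased in step 6; the closest known reaction types are the aminium-salt-catalysed cation-radical vinylcyclobutane-to-cyclohexene rearrangement and the electron-transfer ring opening of the α-pinene radical cation.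

Step 6
Reactants: 14 cyclohexenyl silyl ether; 15 malonyl dichloride
Product: 17 (1R,5S,7R)-4-hydroxy-8,8-dimethyl-1,7-bis(3-methylbut-2-en-1-yl)bicyclo[3.3.1]non-3-ene-2,9-dione, via keto acid chloride 16 (not isolated)
Conditions: malonyl dichloride, Et2O, −20 °C to rt; then KOH, BnEt3NCl, H2O
Reagents that add atoms: malonyl dichloride, O=C(Cl)CC(=O)Cl
Why: Effenberger cyclisation (C-acylation of the silyl enol ether at C5, then intramolecular C-acylation at C1 through the enol): the malonyl bridge must span C1 and C5 diaxially and closes through the chair in which the C7 prenyl group stays equatorial (exo), so the purchased C7 centre fixes both bridgeheads.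

Step 7
Reactants: 17 bicyclic trione; 18 prenol (3-methylbut-2-en-1-ol)
Product: 19 (1R,5S,7R)-8,8-dimethyl-1,7-bis(3-methylbut-2-en-1-yl)-2-[(3-methylbut-2-en-1-yl)oxy]bicyclo[3.3.1]non-2-ene-4,9-dione
Conditions: prenol, PPh3, DIAD, THF, 0 °C to rt; chromatography to remove the 4-prenyloxy regioisomer
Reagents that add atoms: prenol, CC(C)=CCO
Why: Mitsunobu O-alkylation of the vinylogous acid gives the vinylogous ester without C-alkylation; the isomer that keeps the C4 carbonyl next to the C5–H is carried on, and no stereocentre is touched.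

Step 8
Reactants: 19 prenyl vinylogous ester; 20 benzoyl chloride
Product: 22 (1R,5S,7R)-5-benzoyl-8,8-dimethyl-1,7-bis(3-methylbut-2-en-1-yl)-2-[(3-methylbut-2-en-1-yl)oxy]bicyclo[3.3.1]non-2-ene-4,9-dione, via bridgehead lithium compound 21 (not isolated)
Conditions: LiN(i-Pr)2 (LDA), THF, −78 °C; then BzCl, −78 to −40 °C
Reagents that add atoms: benzoyl chloride, O=C(Cl)c1ccccc1
Why: Bridgehead lithiation/acylation: the C5–H flanked by the C4 and C9 carbonyls is the kinetically most acidic site, and the bicycle locks its configuration, so acylation proceeds with retention.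

Step 9
Reactants: 22 benzoylated prenyl vinylogous ester
Product: 23 (1R,5S,7R)-5-benzoyl-4-hydroxy-8,8-dimethyl-1,3,7-tris(3-methylbut-2-en-1-yl)bicyclo[3.3.1]non-3-ene-2,9-dione (CNP0284108.1)
Conditions: Pd(PPh3)4 (5 mol %), THF, 40 °C
Reagents that add atoms: none
Why: Tsuji–Trost-type O-to-C allyl transposition: zerovalent palladium ionises the prenyl vinylogous ester and the soft C3 carbon of the trione enolate recaptures the unhindered primary prenyl terminus irreversibly, installing the linear C3 prenyl group and unveiling the enol without touching a stereocentre.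

## Compound list

1 | (1R,5R)-(+)-α-pinene | CC1=CC[C@@H]2C[C@H]1C2(C)C | starting material
2 | ozone | O=[O+][O-] | starting material
3 | secondary ozonide (1,2,4-trioxolane) of 1 | CC12OOC(O1)C[C@@H]1C[C@H]2C1(C)C | intermediate
4 | 2-[(1S,3S)-3-acetyl-2,2-dimethylcyclobutyl]acetaldehyde (cis-pinonaldehyde) | CC(=O)[C@H]1C[C@@H](CC=O)C1(C)C | intermediate
5 | isopropyltriphenylphosphonium iodide | CC(C)[P+](c1ccccc1)(c1ccccc1)c1ccccc1.[I-] | starting material
6 | 1-[(1S,3R)-2,2-dimethyl-3-(3-methylbut-2-en-1-yl)cyclobutyl]ethan-1-one | CC(=O)[C@H]1C[C@@H](CC=C(C)C)C1(C)C | intermediate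
7 | prenyl bromide (1-bromo-3-methylbut-2-ene) | CC(C)=CCBr | starting material
8 | lithium enolate of 6 (terminal, CH2=C(OLi)–) | C=C(O[Li])[C@H]1C[C@@H](CC=C(C)C)C1(C)C | intermediate
9 | 1-[(1S,3R)-2,2-dimethyl-3-(3-methylbut-2-en-1-yl)cyclobutyl]-5-methylhex-4-en-1-one | CC(C)=CCCC(=O)[C@H]1C[C@@H](CC=C(C)C)C1(C)C | intermediate
10 | tert-butyldimethylsilyl chloride | CC(C)(C)[Si](C)(C)Cl | starting material
11 | lithium enolate of 9 (side-chain enolate) | CC(C)=CCC=C(O[Li])[C@H]1C[C@@H](CC=C(C)C)C1(C)C | intermediate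
12 | tert-butyl({1-[(1S,3R)-2,2-dimethyl-3-(3-methylbut-2-en-1-yl)cyclobutyl]-5-methylhexa-1,4-dien-1-yl}oxy)dimethylsilane (Z/E mixture) | CC(C)=CCC=C(O[Si](C)(C)C(C)(C)C)[C@H]1C[C@@H](CC=C(C)C)C1(C)C | intermediate
13 | ring-opened distonic radical cation (tertiary cation at the CMe2 carbon, 2-silyloxyallyl radical) | C[C+](C)[C@H](CC=C(C)C)CC=C(O[Si](C)(C)C(C)(C)C)[CH]CC=C(C)C | intermediate
14 | tert-butyl{[(4R)-5,5-dimethyl-4,6-bis(3-methylbut-2-en-1-yl)cyclohex-1-en-1-yl]oxy}dimethylsilane (both C6 epimers) | CC(C)=CC[C@@H]1CC=C(O[Si](C)(C)C(C)(C)C)C(CC=C(C)C)C1(C)C | intermediate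
15 | malonyl dichloride | O=C(Cl)CC(=O)Cl | starting material
16 | 3-[(5R)-4,4-dimethyl-3,5-bis(3-methylbut-2-en-1-yl)-2-oxocyclohexyl]-3-oxopropanoyl chloride | O=C(Cl)CC(=O)C1C[C@@H](CC=C(C)C)C(C)(C)C(CC=C(C)C)C1=O | intermediate
17 | (1R,5S,7R)-4-hydroxy-8,8-dimethyl-1,7-bis(3-methylbut-2-en-1-yl)bicyclo[3.3.1]non-3-ene-2,9-dione | C1=C(O)[C@@H]2C[C@@H](CC=C(C)C)C(C)(C)[C@](CC=C(C)C)(C1=O)C2=O | intermediate
18 | prenol (3-methylbut-2-en-1-ol) | CC(C)=CCO | starting material
19 | (1R,5S,7R)-8,8-dimethyl-1,7-bis(3-methylbut-2-en-1-yl)-2-[(3-methylbut-2-en-1-yl)oxy]bicyclo[3.3.1]non-2-ene-4,9-dione | O=C1C=C(OCC=C(C)C)[C@@]2(CC=C(C)C)C(C)(C)[C@H](CC=C(C)C)C[C@@H]1C2=O | intermediate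
20 | benzoyl chloride | O=C(Cl)c1ccccc1 | starting material
21 | C5 bridgehead lithium derivative of 19 | O=C1C=C(OCC=C(C)C)[C@@]2(CC=C(C)C)C(C)(C)[C@H](CC=C(C)C)C[C@]1([Li])C2=O | intermediate
22 | (1R,5S,7R)-5-benzoyl-8,8-dimethyl-1,7-bis(3-methylbut-2-en-1-yl)-2-[(3-methylbut-2-en-1-yl)oxy]bicyclo[3.3.1]non-2-ene-4,9-dione | O=C1C=C(OCC=C(C)C)[C@@]2(CC=C(C)C)C(C)(C)[C@H](CC=C(C)C)C[C@]1(C(=O)c3ccccc3)C2=O | intermediate
23 | (1R,5S,7R)-5-benzoyl-4-hydroxy-8,8-dimethyl-1,3,7-tris(3-methylbut-2-en-1-yl)bicyclo[3.3.1]non-3-ene-2,9-dione | CC(C)=CCC1=C(O)[C@]2(C(=O)c3ccccc3)C[C@@H](CC=C(C)C)C(C)(C)[C@](CC=C(C)C)(C1=O)C2=O | target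

## Step count and risks

Total step count: 9. Longest linear sequence: 9 steps (fully linear from 1).

**Step 5 (proposed new step).** The radical cation could instead fragment by cycloreversion, lose a proton from the tertiary cation to give a ring-opened dienol ether, lose the silyl group, or undergo a hydride shift at the carbon that becomes C7. The fallback uses known chemistry, sets out from 6 and comes back at 14. Irradiation of 6 at about 300 nm brings about the Norrish type 2 cleavage known for cis-pinonic acid (γ-hydrogen abstraction from the ring methyl cis to the acyl group, then β-cleavage) and opens the cyclobutane to (5S)-8-methyl-5-(prop-1-en-2-yl)non-7-en-2-one F1. Kinetic enolate alkylation (LDA, prenyl bromide 7) gives (9S)-2,12-dimethyl-9-(prop-1-en-2-yl)trideca-2,11-dien-6-one F2. Cobalt-catalysed Markovnikov hydrochlorination (Co(BF4)2·6H2O, salicylaldimine ligand, PhSiH3, TsCl, t-BuOOH, EtOH), which prefers the 1,1-disubstituted alkene over the two trisubstituted ones, gives (9S)-9-(2-chloropropan-2-yl)-2,12-dimethyltrideca-2,11-dien-6-one F3. LDA/Me3SiCl then gives {[(9S)-9-(2-chloropropan-2-yl)-2,12-dimethyltrideca-2,5,11-trien-6-yl]oxy}trimethylsilane F4; the regioisomeric enol ether cannot close a six-membered ring and returns F3 on work-up. TiCl4 (CH2Cl2, −78 °C) effects an intramolecular Reetz-type tert-alkylation to (4S)-3,3-dimethyl-2,4-bis(3-methylbut-2-en-1-yl)cyclohexan-1-one F5, and kinetic enolisation toward the less hindered CH2 (LDA, TBSCl 10, DMPU) returns to 14.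

**Step 6.** Effenberger cyclisations of this substrate type are known but low-yielding (enol lactone and O-acylation by-products). The fallback sets out from 14 and comes back at 17. A Mukaiyama-type C-acylation of 14 with methyl 3-chloro-3-oxopropanoate (TiCl4, CH2Cl2, −78 °C) gives methyl 3-[(5R)-4,4-dimethyl-3,5-bis(3-methylbut-2-en-1-yl)-2-oxocyclohexyl]-3-oxopropanoate F6. A separate Dieckmann-type closure (KOt-Bu, THF, then acid work-up) forms the C1–C2 bond through the C1 enolate and gives 17, driven by formation of the stable vinylogous acid salt.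

**Step 8.** Bridgehead substitutions on these cores are sensitive to the electrophile, and C3 deprotonation or O-acylation may compete. The fallback sets out from 19 and comes back at 22. The bridgehead lithium compound is trapped with the smaller and more reactive benzaldehyde to give (1R,5R,7R)-5-[hydroxy(phenyl)methyl]-8,8-dimethyl-1,7-bis(3-methylbut-2-en-1-yl)-2-[(3-methylbut-2-en-1-yl)oxy]bicyclo[3.3.1]non-2-ene-4,9-dione F7 (carbinol epimers), and Dess–Martin periodinane oxidises the carbinol to 22.

Further compounds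
F1 | step 5 | (5S)-8-methyl-5-(prop-1-en-2-yl)non-7-en-2-one | CC(=O)CC[C@@H](CC=C(C)C)C(C)=C
F2 | step 5 | (9S)-2,12-dimethyl-9-(prop-1-en-2-yl)trideca-2,11-dien-6-one | CC(C)=CCCC(=O)CC[C@@H](CC=C(C)C)C(C)=C
F3 | step 5 | (9S)-9-(2-chloropropan-2-yl)-2,12-dimethyltrideca-2,11-dien-6-one | CC(C)=CCCC(=O)CC[C@@H](CC=C(C)C)C(C)(C)Cl
F4 | step 5 | {[(9S)-9-(2-chloropropan-2-yl)-2,12-dimethyltrideca-2,5,11-trien-6-yl]oxy}trimethylsilane | CC(C)=CCC=C(O[Si](C)(C)C)CC[C@@H](CC=C(C)C)C(C)(C)Cl
F5 | step 5 | (4S)-3,3-dimethyl-2,4-bis(3-methylbut-2-en-1-yl)cyclohexan-1-one | O=C1CC[C@@H](CC=C(C)C)C(C)(C)C1CC=C(C)C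
F6 | step 6 | methyl 3-[(5R)-4,4-dimethyl-3,5-bis(3-methylbut-2-en-1-yl)-2-oxocyclohexyl]-3-oxopropanoate | COC(=O)CC(=O)C1C[C@@H](CC=C(C)C)C(C)(C)C(CC=C(C)C)C1=O
F7 | step 8 | (1R,5R,7R)-5-[hydroxy(phenyl)methyl]-8,8-dimethyl-1,7-bis(3-methylbut-2-en-1-yl)-2-[(3-methylbut-2-en-1-yl)oxy]bicyclo[3.3.1]non-2-ene-4,9-dione | O=C1C=C(OCC=C(C)C)[C@@]2(CC=C(C)C)C(C)(C)[C@H](CC=C(C)C)C[C@]1(C(O)c3ccccc3)C2=O
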